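Time is the budget while solid reagent is left and substrate stands in excess: if the runs so far are read rightly, each hour of stirring then draws a nearly constant amount of coupling partner out of the solid reagent.

| setting | beta | alpha | theta | cedar | birch | alder | maple | oak |
|---|---|---|---|---|---|---|---|---|
| substrate | 0.013 M (in portions, 4) | 0.25 M (in portions, 4) | 0.080 M (in portions, 4) | 0.020 M (in portions, 4) | 0.30 M (in portions, 4) | 0.080 M (in portions, 4) | 0.25 M (in portions, 4) | 0.050 M (in portions, 4) |
| solid reagent | 1.8 equiv | 1.8 equiv | 0.70 equiv | 0.590 equiv | 1.80 equiv | 1.80 equiv | 1.80 equiv | 0.450 equiv |
| remark | run made earlier; portions every 8.0 min | run made earlier; portions every 8.0 min | run made earlier; portions every 8.0 min | the portions of substrate follow each other after 12 min, the first at the start | the portions of substrate follow each other after 25 min, the first at the start | the portions of substrate follow each other after 8.0 min, the first at the start | the portions of substrate follow each other after 12 min, the first at the start | the portions of substrate follow each other after 8.0 min, the first at the start |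
| time |  |  |  | 10 h | 10 h | 10 h | 10 h | 10 h |

| run | time / h | product / % |
|---|---|---|
| beta | 0.500 | 6.1 |
| beta | 1.00 | 20.2 |
| beta | 1.50 | 32.8 |
| beta | 2.50 | 55.9 |
| beta | 4.00 | 79.5 |
| beta | 8.00 | 98.2 |
| alpha | 0.500 | 1.6 |
| alpha | 1.00 | 2.5 |
| alpha | 1.50 | 4.7 |
| alpha | 2.50 | 7.3 |
| alpha | 4.00 | 10.5 |
| alpha | 8.00 | 21.7 |
| theta | 0.500 | 2.6 |
| theta | 1.00 | 7.4 |
| theta | 2.00 | 14.3 |
| theta | 4.00 | 30.4 |
| theta | 8.00 | 58.5 |

(scatter of a reading: 0.5 percentage points)

* the flasks by amount of product, in percent of the substrate charged, highest first, at 10 h (cedar / birch / alder / maple / oak)
* the amount of product, in percent of the substrate charged of the flask you put first, at 10 h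
* the amount of product, in percent of the substrate charged of the flask you put last, at 10 h

- what is said of released group includes idle adduct
- solid reagent is a solid; its amount is given per volume of the solution
- steps under discussion: substrate + coupling partner <-> product + released group; solid reagent <-> coupling partner; substrate + released group <-> idle adduct; released group -> by-product carried off
- at the start none of the solid reagent is in solution

1. Run alpha made 0.0542 M of product in 8.00 h, and run theta made 0.0468 M, although its substrate charge was 0.080 M against 0.25 M. So across these two runs, whose solid charges differ as well, the output reads close to zero order in substrate. Run alpha reads S = 0.00678 M h⁻¹, S being the supply ceiling: molar product per hour with substrate in excess.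

2. The readings bracket S as estimates, not as strict bounds. Run theta, whose substrate was falling, gives 0.00585 M h⁻¹ as the low end; run alpha at 2.50 h gives 0.00730 M h⁻¹ as the high end, a reading that carries its scatter.

3. Multiplying by 10 h and dividing by the charge brackets maple between 23.4% and 29.2%, and birch between 19.5% and 24.3%.

4. In cedar and oak the solid reagent is the limiting reagent. At S, cedar's solid reagent is delivered in 1.74 h and oak's in 3.32 h, both shorter than the time allowed. Their caps are therefore 0.590 and 0.450 equivalents of product, and run beta's 98.2% shows dilute substrate still converting, so the yields should sit close under those caps.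

5. For alder, S gives a crude roof of 84.8%. Run theta, with the same substrate charge and less solid, gives an estimated floor of 58.5% at 8.00 h. Its last slope, carried on, adds 14 percentage points over the remaining time, which brings the estimated roof down to 72.5%.

The forecast, alder > cedar > oak > maple > birch with 70% and 22%, holds that “dissolution of the solid limits it”, and both numbers lie inside these brackets.

The flasks give alder > cedar > oak > maple > birch: alder 72.1%, cedar 59.0%, oak 45.0%, maple 27.2%, birch 22.8%.

    substrate + coupling partner ⇌ product + released group (K = 1.80, k = 2.20 M⁻¹ min⁻¹)
    solid reagent ⇌ coupling partner, rate k2*(cs2 - [coupling partner]) while solid is left; crystals form when [coupling partner] > cs2 (solubility = 6.60 mM, k = 0.0180 min⁻¹)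
    substrate + released group ⇌ idle adduct, settled at all times (K = 32.0 M⁻¹)
    released group → by-product carried off (k = 0.430 min⁻¹)

In birch at 5.00 h, the half-life of coupling partner by the forward coupling step alone is 1.2 min, shorter than the 38.5 min of ln(2)/k2 for going into solution. In birch at 10.0 h, coupling partner is made, each step taken net, 1.00 times as fast as it is used up, and it stands at 2.69 × 10⁻⁴ M against a solubility of 6.6 mM. S then gives 22.6% for birch, which holds 22.8%. Read at 2.5 h, S gives 5.65% for the same flask birch, which holds 5.62%.

Readings and results were generated by integration from invented constants.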